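## The problem

Target 14 is a 3-methylfuran-2(5H)-one (ring atoms O1, C2 carbonyl, C3 bearing the methyl group, C4 bearing the chain, C5 the ring CH2). Its C4 substituent is an unbranched hexadecyl chain ending in an (S)-configured CH(OAc)CH3 unit. Fourteen methylene groups separate the ring from the carbinol carbon, so the synthesis must deliver a long polymethylene with two different, cleanly differentiated ends from cheap long-chain material. The single stereocentre is too remote from the ring for either end to control the other, so it has to be imported or set by a reagent and afterwards only preserved. The secondary acetate rules out hydroxide, alkoxide, hydride and organometallic reagents once it is in place, and any aldehyde on the way is enolisable and aldol-prone. The butenolide is fragile as well (acidic C5 protons, double-bond migration, ring opening, conjugate addition), and its tetrasubstituted C3=C4 alkene is best made in the ring-closing event, where the ring fixes the geometry. Once C3=C4 is read as the product of a carbonyl olefination, C4 is a ketone carbon and C5 its oxygen-bearing neighbour, so C4–C5 is the C2–C1 bond of a 1-hydroxy-2-alkanone. Such a 1,2-dioxygenated pair can be joined from two carbonyl carbons, the chain aldehyde and formaldehyde, provided one of them reacts as an acyl anion.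

## Retrosynthesis

**C3=C4 (14 ⇒ 13).** The ring double bond is cut first, giving the acyclic keto phosphonate ester 13. The neighbouring cut, lactonisation of a (Z)-γ-hydroxy enoate, would require a stereodefined tetrasubstituted alkene; the intramolecular olefination needs none, because the ring dictates the geometry. The forward reaction must close a five-membered ring onto a ketone with a base mild enough for the acetate. A Horner–Wadsworth–Emmons reaction with LiCl and an amine base meets this.

**O1–C2 (13 ⇒ 11 + 12).** Cutting the ester bond releases the hydroxymethyl ketone 11 and racemic 2-(diethoxyphosphoryl)propanoic acid 12. Acid 12 is commercial and supplies C2, C3 and the C3 methyl group in one piece. The only demand on the forward step is acylation of the single free hydroxyl of 11 without disturbing the ketone.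

**C4–C5 (11 ⇒ 8 + 9), the key disconnection.** The bond between the ketone carbon and the CH2OH carbon is cut to the C17 aldehyde 8 and formaldehyde 9, to be united through the catalytically generated acyl-anion equivalent 10. The neighbouring cut, between C4 and the chain, would need a long-chain organometallic and a glycolic acid derivative, which the acetate cannot tolerate. Oxidative routes from a C18 alkene cost more steps and are kept as a reserve. The acyloin cut removes one carbon as the cheapest C1 unit and is catalytic, redox-neutral and free of protecting groups. The forward reaction must favour crossed over homo-coupling and leave the acetate alone.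

**Aldehyde and acetate (8 ⇒ 6 ⇒ 5).** Aldehyde 8 is the anti-Markovnikov hydration product of the terminal alkyne 6, reached through the alkenylborane 7. Acetate 6 comes from alcohol 5. The hydroxyl has to be masked before 12 is introduced, since two hydroxyls would compete, and the acetate is the group the target carries. It therefore serves as its own protecting group through four steps, all of which must be non-nucleophilic and at most weakly basic.

**Triple-bond relocation (5 ⇒ 4).** No skeletal bond is cut; the terminal alkyne of 5 is traced to the internal alkyne of 4 by a base-mediated zipper isomerisation. This lets the whole chain come from a cheap monofunctional C14 alkyne instead of a non-commercial α,ω-difunctional C14 piece. The forward reaction must walk the triple bond twelve positions without touching the carbinol configuration.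

**C3–C4 of the chain (4 ⇒ 1 + 2).** The homopropargylic alcohol 4 is cut between the carbinol-adjacent CH2 and the alkyne into tetradec-1-yne 1 (as its acetylide 3) and (S)-propylene oxide 2. Attack occurs at the unsubstituted epoxide carbon, so the stereocentre of 2 is never a reacting centre. The priority order O > CH2 > CH3 > H is the same before and after, so (S)-2 gives the (S) series through to 14.

## Roads not taken

**Alternative 1:** The cut runs through O1–C2 and C2–C3. The whole C2 carbonyl is inserted as carbon monoxide into the allenol (S)-2-[15-(tert-butyldimethylsilyloxy)hexadecyl]buta-2,3-dien-1-ol A1 under Ru3(CO)12 (zerovalent ruthenium) and NEt3. This gives the silyl-protected butenolide A2 and turns the allene terminus into the C3 methyl group.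
- Merits: two ring bonds and the methyl group arise in one catalytic, atom-economical step with no phosphorus waste, and the position of the double bond is unambiguous.
- Weak points for this target: A1 needs its own C–C bond formation between the long chain and a four-carbon propargylic or allenic unit, realistically through organomagnesium and copper chemistry. That excludes the acetate, forces the silyl ether and adds a desilylation and an acetylation after ring formation. The chain component, a C15 halide carrying the protected (S)-carbinol, is itself several steps from commercial material. The carbonylation also needs CO pressure and heating.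
- Comparison: as a ring-forming event this road is better than the two-step esterification and olefination used here. The chosen plan sets against it commercial inputs throughout, no protecting-group exchange and a shorter overall sequence.

**Alternative 2:** The cut is the carbinol C–H bond. The methyl ketone 3-methyl-4-(15-oxohexadecyl)furan-2(5H)-one A3 would be reduced late by an (S)-selective NAD(P)H-dependent ketoreductase with isopropanol recycling to the carbinol A4, which is then acetylated to 14.
- Merits: methyl ketones are among the best ketoreductase substrates, either enantiomer is available by choice of enzyme, and the optical purity does not depend on a purchased epoxide.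
- Weak points: the step does not address the ring, so A3 must still be made. A ketone at the chain end would then have to coexist with the aldehyde chemistry or be masked. A3 is very lipophilic, which calls for cosolvent and enzyme screening. The base-sensitive, electron-poor butenolide must survive aqueous buffer, and a separate acetylation follows.
- Comparison: in stereochemical flexibility this road is better. The chosen plan sets against it that the stereocentre costs no step, since it is bought in 2, and that the acetate is already in place and protects the carbinol over the last four steps.

**Alternative 3:** The cut is O1–C5 of a furan surrogate. The one-carbon-longer alkyne (S)-octadec-17-yn-2-yl acetate A5 would be cyclopropenated with an α-diazopropionate to ethyl 2-[(S)-15-acetoxyhexadecyl]-1-methylcycloprop-2-ene-1-carboxylate A6. Under CuI (monovalent copper) or Rh2(OAc)4 (divalent rhodium), A6 would open and reclose through the ester oxygen to the 2-ethoxyfuran A7, whose hydrolysis gives 14.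
- Merits: it needs three steps from a terminal alkyne against four here, avoids an aldehyde, and installs all ring carbons in the cyclopropenation.
- Weak points: α-alkyl diazoesters tend to undergo 1,2-hydride shift in the metal carbene instead of cyclopropenation. The ring opening of A6 can cleave either cyclopropene single bond, and only one mode gives the 3,4-disubstituted pattern, the other leading to a 5-substituted isomer. Hydrolysis of A7 can also deliver the deconjugated lactone.
- Comparison: on step count from the alkyne stage this road is one step better. The chosen plan sets against it that each of its steps is an established reaction on this substrate class, and that the ring substitution pattern follows from the order of bond formation, not from catalyst choice.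

Key step: step 5

Assumption: acid 12 is used as the racemate; the two epimers of 13 that result converge in step 7, where that carbon becomes sp2.

## Route

Step 1
Reactants: 1 tetradec-1-yne; 2 (S)-propylene oxide
Product: 4 (S)-heptadec-4-yn-2-ol, via lithium tetradec-1-yn-1-ide 3 (not isolated)
Conditions: n-BuLi, THF, −78 °C; BF3·OEt2, −78 °C; then 2, −78 °C
Reagents that add atoms: n-butyllithium, [Li]CCCC (supplies the lithium of 3; nothing from it remains in 4)
Why: Deprotonation gives acetylide 3, which opens the BF3-activated epoxide by SN2 attack at the unsubstituted carbon (Yamaguchi–Hirao alkynylation). The stereocentre of 2 is not a reacting centre, so its (S) configuration is carried into 4 unchanged.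

Step 2
Reactants: 4 (S)-heptadec-4-yn-2-ol
Product: 5 (S)-heptadec-16-yn-2-ol
Conditions: KH, H2N(CH2)3NH2, rt (forms KNH(CH2)3NH2); then 4, 0 °C to rt; then H2O
Reagents that add atoms: none
Why: Alkyne zipper reaction: repeated propargyl–allenyl proton shifts move the triple bond along the chain until it is trapped irreversibly as the terminal acetylide. Migration past the alkoxide-bearing carbon is blocked and that carbon is not deprotonated, so the configuration should be retained.

Step 3
Reactants: 5 (S)-heptadec-16-yn-2-ol
Product: 6 (S)-heptadec-16-yn-2-yl acetate
Conditions: Ac2O, pyridine, DMAP (cat.), CH2Cl2, 0 °C to rt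
Reagents that add atoms: acetic anhydride, CC(=O)OC(C)=O
Why: DMAP-catalysed O-acylation of a secondary alcohol; the C–O bond of the stereocentre is not broken, so the configuration is retained.

Step 4
Reactants: 6 (S)-heptadec-16-yn-2-yl acetate
Product: 8 (S)-17-oxoheptadecan-2-yl acetate, via E-alkenyl(dicyclohexyl)borane 7 (not isolated)
Conditions: Cy2BH (from BH3·SMe2, cyclohexene), THF, 0 °C to rt; then 30% H2O2, pH 7–8 phosphate buffer, 0 °C to rt
Reagents that add atoms: dicyclohexylborane, B(C1CCCCC1)C1CCCCC1 (boron and cyclohexyl groups of 7 only); hydrogen peroxide, OO (aldehyde oxygen of 8)
Why: Brown hydroboration with a bulky dialkylborane adds once, syn and anti-Markovnikov, to the terminal alkyne; oxidation of the C–B bond gives the enol and hence the aldehyde. Dialkylboranes do not reduce esters, and the buffered oxidation spares both the acetate and the enolisable aldehyde.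

Step 5
Reactants: 8 (S)-17-oxoheptadecan-2-yl acetate; 9 paraformaldehyde (source of formaldehyde)
Product: 11 (S)-18-hydroxy-17-oxooctadecan-2-yl acetate, via Breslow enaminol 10 (not isolated)
Conditions: 3-ethylbenzothiazolium bromide (10 mol%), iPr2NEt (20 mol%), (CH2O)n (5 equiv), THF, 60 °C, slow addition of 8
Reagents that add atoms: 3-ethylbenzothiazolium bromide, CC[n+]1csc2ccccc12.[Br-] (carbene unit of 10 only; released again)
Why: iPr2NEt deprotonates the benzothiazolium salt at C2 and the carbene adds to the aldehyde carbon of 8; proton transfer gives the Breslow enaminol 10, an acyl-anion equivalent. 10 attacks monomeric formaldehyde released from 9, and collapse of the adduct expels the carbene and leaves 11, in which the former aldehyde carbon (C4 of the future ring) is bonded to the new CH2OH carbon (C5). The closest known reaction type is the thiazolium-catalysed crossed acyloin hydroxymethylation of aliphatic aldehydes with paraformaldehyde to 1-hydroxy-2-alkanones. No ring is closed and no stereocentre is formed; the (S)-acetoxy carbinol is fourteen methylenes away and is not touched by the weakly basic, metal-free, aprotic medium. The step needs crossed over homo-coupling: formaldehyde in excess is the most electrophilic and least hindered acceptor for 10, 8 is kept dilute by slow addition, and benzothiazolylidenes are comparatively sluggish in the homo-acyloin condensation of higher aldehydes. It also needs the right sense of crossed coupling: any adduct that still carries an aldehyde (a homo-acyloin precursor or the isomeric 2-hydroxy aldehyde) stays connected to the cycle through retro-acyloin and enediol equilibria, whereas ketone 11 cannot form a Breslow intermediate and should accumulate as the sink.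

Step 6
Reactants: 11 (S)-18-hydroxy-17-oxooctadecan-2-yl acetate; 12 2-(diethoxyphosphoryl)propanoic acid (racemic)
Product: 13 (17S)-17-acetoxy-2-oxooctadecyl 2-(diethoxyphosphoryl)propanoate (both epimers at the phosphonate α-carbon)
Conditions: DCC, DMAP (cat.), CH2Cl2, 0 °C to rt
Reagents that add atoms: none
Why: Steglich esterification of the only free hydroxyl, a primary one, under neutral conditions that leave the ketone and the acetate alone. The new stereocentre α to phosphorus is not controlled and need not be, since it is erased in step 7.

Step 7
Reactants: 13 (17S)-17-acetoxy-2-oxooctadecyl 2-(diethoxyphosphoryl)propanoate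
Product: 14 (S)-16-(4-methyl-5-oxo-2,5-dihydrofuran-3-yl)hexadecan-2-yl acetate [(S)-4-(15-acetoxyhexadecyl)-3-methylfuran-2(5H)-one]
Conditions: LiCl, DBU, MeCN, 0 °C to rt
Reagents that add atoms: none
Why: Intramolecular Horner–Wadsworth–Emmons olefination under Masamune–Roush conditions: the lithium-chelated phosphonate is deprotonated by the amine base and adds to the ketone in a 5-exo-trig sense. Loss of diethyl phosphate gives the endocyclic tetrasubstituted C3=C4 bond, whose geometry the ring fixes. No nucleophile or strong base is present to cleave the acetate.

## Compound list

1 | tetradec-1-yne | C#CCCCCCCCCCCCC | starting material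
2 | (S)-propylene oxide, (S)-2-methyloxirane | C[C@H]1CO1 | starting material
3 | lithium tetradec-1-yn-1-ide (formed in the flask) | [Li]C#CCCCCCCCCCCCC | intermediate
4 | (S)-heptadec-4-yn-2-ol | C[C@H](O)CC#CCCCCCCCCCCCC | intermediate
5 | (S)-heptadec-16-yn-2-ol | C[C@H](O)CCCCCCCCCCCCCC#C | intermediate
6 | (S)-heptadec-16-yn-2-yl acetate | CC(=O)O[C@@H](C)CCCCCCCCCCCCCC#C | intermediate
7 | (S,E)-17-(dicyclohexylboranyl)heptadec-16-en-2-yl acetate (formed in the flask) | CC(=O)O[C@@H](C)CCCCCCCCCCCCC/C=C/B(C1CCCCC1)C1CCCCC1 | intermediate
8 | (S)-17-oxoheptadecan-2-yl acetate | CC(=O)O[C@@H](C)CCCCCCCCCCCCCCC=O | intermediate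
9 | paraformaldehyde (formaldehyde unit) | C=O | starting material
10 | Breslow enaminol: (S)-17-(3-ethylbenzothiazol-2(3H)-ylidene)-17-hydroxyheptadecan-2-yl acetate (formed in the flask) | CCN1c2ccccc2SC1=C(O)CCCCCCCCCCCCCC[C@H](C)OC(C)=O | intermediate
11 | (S)-18-hydroxy-17-oxooctadecan-2-yl acetate | CC(=O)O[C@@H](C)CCCCCCCCCCCCCCC(=O)CO | intermediate
12 | 2-(diethoxyphosphoryl)propanoic acid (racemic) | CCOP(=O)(OCC)C(C)C(=O)O | starting material
13 | (17S)-17-acetoxy-2-oxooctadecyl 2-(diethoxyphosphoryl)propanoate (epimers at the phosphonate α-carbon) | CC(=O)O[C@@H](C)CCCCCCCCCCCCCCC(=O)COC(=O)C(C)P(=O)(OCC)OCC | intermediate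
14 | (S)-16-(4-methyl-5-oxo-2,5-dihydrofuran-3-yl)hexadecan-2-yl acetate | CC(=O)O[C@@H](C)CCCCCCCCCCCCCCC1=C(C)C(=O)OC1 | target

## Step count and least certain steps

Total step count: 7. Longest linear sequence: 7 steps (1 and 2 to 14).

**Step 5 (key step).** Carbene-mediated self-condensation of formaldehyde and homo-acyloin dimerisation of the long-chain aldehyde may compete with the crossed coupling, and amine-promoted aldol condensation of the enolisable aldehyde may consume material. The cause is that each carbonyl partner can act as donor or acceptor towards the same catalyst. The fallback sets out from 8 and returns at 11; it makes the C4–C5 bond by normal-polarity olefination and installs the oxidation pattern afterwards. Wittig methylenation of 8 (Ph3P=CH2 from Ph3PCH3Br and KN(SiMe3)2, THF, −78 to 0 °C) should give (S)-octadec-17-en-2-yl acetate F1. Dihydroxylation (OsO4 cat., N-methylmorpholine N-oxide, acetone/H2O) should give (2S)-17,18-dihydroxyoctadecan-2-yl acetate F2 as a mixture of C17 epimers, which is of no consequence. Heating with Bu2SnO in toluene with removal of water should give the stannylene acetal (2S)-16-(2,2-dibutyl-1,3,2-dioxastannolan-4-yl)hexadecan-2-yl acetate F3. Its brominolysis (Br2, CH2Cl2, rt) oxidises the secondary carbinol selectively and should deliver 11.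

**Step 2.** Incomplete migration of the triple bond over twelve positions would leave positional isomers that are hard to separate, and prolonged exposure to the amide base risks decomposition. The fallback sets out from 2 and returns at 8; it avoids any isomerisation by building the chain from two alkenes. Undec-10-en-1-ylmagnesium bromide F4 (from 11-bromoundec-1-ene and Mg) opens 2 under CuI catalysis (THF, −30 °C) at the unsubstituted carbon to give (S)-tetradec-13-en-2-ol F5. Acetylation (Ac2O, pyridine, DMAP) gives (S)-tetradec-13-en-2-yl acetate F6. Cross-metathesis with excess pent-4-enal (second-generation Grubbs catalyst RuCl2(=CHPh)(PCy3)(H2IMes), CH2Cl2, 40 °C) gives (S)-17-oxoheptadec-13-en-2-yl acetate F7 as an E/Z mixture. Hydrogenation of the alkene (H2, Pd on carbon, EtOAc) then gives 8.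

**Step 4.** A second hydroboration of the alkenylborane, hydrolysis of the acetate during the oxidative work-up, or self-condensation of the aldehyde could lower the return. The fallback sets out from 6 and returns at 8; it reaches the aldehyde through an alkene and a primary alcohol. Semi-hydrogenation (H2, Lindlar catalyst: Pd on CaCO3 poisoned with Pb(OAc)2, quinoline, hexane) should give (S)-heptadec-16-en-2-yl acetate F8. Hydroboration with 9-borabicyclo[3.3.1]nonane followed by NaBO3·4H2O should give (S)-17-hydroxyheptadecan-2-yl acetate F9. Dess–Martin periodinane in CH2Cl2 then oxidises the primary alcohol to 8.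

**Step 7.** Enolisation of the α-acyloxy ketone may outrun the slow formation of a tetrasubstituted alkene, leading to acyl migration or intermolecular condensation, and excess amidine base may shift the double bond out of conjugation. The fallback sets out from 11 and returns at 14; it closes the ring by carbonyl addition and forms the alkene in a separate dehydration. Acylation of 11 with 2-bromopropanoyl bromide (pyridine, CH2Cl2, 0 °C) should give (17S)-17-acetoxy-2-oxooctadecyl 2-bromopropanoate F10. An intramolecular Reformatsky reaction (Zn dust, THF, reflux) should close the ring to the β-hydroxy lactone (2S)-16-(3-hydroxy-4-methyl-5-oxooxolan-3-yl)hexadecan-2-yl acetate F11, as a mixture of diastereomers. Dehydration towards the acidic C3 hydrogen (SOCl2, pyridine, 0 °C) then gives 14.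

## Further compounds

F1 | step 5 | (S)-octadec-17-en-2-yl acetate | CC(=O)O[C@@H](C)CCCCCCCCCCCCCCC=C
F2 | step 5 | (2S)-17,18-dihydroxyoctadecan-2-yl acetate | CC(=O)O[C@@H](C)CCCCCCCCCCCCCCC(O)CO
F3 | step 5 | (2S)-16-(2,2-dibutyl-1,3,2-dioxastannolan-4-yl)hexadecan-2-yl acetate | CC(=O)O[C@@H](C)CCCCCCCCCCCCCCC1CO[Sn](CCCC)(CCCC)O1
F4 | step 2 | undec-10-en-1-ylmagnesium bromide | C=CCCCCCCCCC[Mg]Br
F5 | step 2 | (S)-tetradec-13-en-2-ol | C[C@H](O)CCCCCCCCCCC=C
F6 | step 2 | (S)-tetradec-13-en-2-yl acetate | CC(=O)O[C@@H](C)CCCCCCCCCCC=C
F7 | step 2 | (S)-17-oxoheptadec-13-en-2-yl acetate (E/Z mixture) | CC(=O)O[C@@H](C)CCCCCCCCCCC=CCCC=O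
F8 | step 4 | (S)-heptadec-16-en-2-yl acetate | CC(=O)O[C@@H](C)CCCCCCCCCCCCCC=C
F9 | step 4 | (S)-17-hydroxyheptadecan-2-yl acetate | CC(=O)O[C@@H](C)CCCCCCCCCCCCCCCO
F10 | step 7 | (17S)-17-acetoxy-2-oxooctadecyl 2-bromopropanoate | CC(=O)O[C@@H](C)CCCCCCCCCCCCCCC(=O)COC(=O)C(C)Br
F11 | step 7 | (2S)-16-(3-hydroxy-4-methyl-5-oxooxolan-3-yl)hexadecan-2-yl acetate | CC(=O)O[C@@H](C)CCCCCCCCCCCCCCC1(O)COC(=O)C1C
A1 | alternative 1 | (S)-2-[15-(tert-butyldimethylsilyloxy)hexadecyl]buta-2,3-dien-1-ol | C[C@H](O[Si](C)(C)C(C)(C)C)CCCCCCCCCCCCCCC(CO)=C=C
A2 | alternative 1 | (S)-4-[15-(tert-butyldimethylsilyloxy)hexadecyl]-3-methylfuran-2(5H)-one | C[C@H](O[Si](C)(C)C(C)(C)C)CCCCCCCCCCCCCCC1=C(C)C(=O)OC1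
A3 | alternative 2 | 3-methyl-4-(15-oxohexadecyl)furan-2(5H)-one | CC(=O)CCCCCCCCCCCCCCC1=C(C)C(=O)OC1
A4 | alternative 2 | (S)-4-(15-hydroxyhexadecyl)-3-methylfuran-2(5H)-one | C[C@H](O)CCCCCCCCCCCCCCC1=C(C)C(=O)OC1
A5 | alternative 3 | (S)-octadec-17-yn-2-yl acetate | CC(=O)O[C@@H](C)CCCCCCCCCCCCCCC#C
A6 | alternative 3 | ethyl 2-[(S)-15-acetoxyhexadecyl]-1-methylcycloprop-2-ene-1-carboxylate | CCOC(=O)C1(C)C=C1CCCCCCCCCCCCCC[C@H](C)OC(C)=O
A7 | alternative 3 | (S)-16-(5-ethoxy-4-methylfuran-3-yl)hexadecan-2-yl acetate | CCOc1occ(CCCCCCCCCCCCCC[C@H](C)OC(C)=O)c1C
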